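**Assumptions.** O‑Benzylsyringaldehyde (1) is taken as a catalogue compound; if it is not, add one step (syringaldehyde, BnBr, K2CO3, DMF). Lignan numbering is used: C7 = ArCH–O, C8 = CH–CH2OH (C9), C8' = CH–CH2Ar (C7'), C9' = ring OCH2. The route has not been run; selectivities quoted are expectations from the reaction types.

## Retrosynthetic overview

1. Target ⇐ hydrogenolysis of the two phenolic benzyl ethers of 11.
2. THF ring (formed last, C7–O–C9') ⇐ acid‑mediated benzylic SN1 cycloetherification of triol 10, which sets C7 trans to C8.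
3. Triol 10 ⇐ LiAlH4 opening of the trans α‑(hydroxybenzyl)‑β‑benzyl‑γ‑butyrolactone 9 ⇐ aldol of (R)‑lactone 8 with aldehyde 1, which sets C8 anti to C8'.
4. Lactone 8 (temporary ring, formed first) ⇐ Evans alkylation of imide 5 with tert‑butyl bromoacetate, which sets C8', then reductive auxiliary removal and lactonisation.
5. Imide 5 ⇐ acid 3 ⇐ aldehyde 1 + Meldrum's acid. Both aryl units come from aldehyde 1.

## Route

**Step 1**
Reactants: 1, 4‑(benzyloxy)‑3,5‑dimethoxybenzaldehyde; 2, Meldrum's acid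
Product: 3, 3‑[4‑(benzyloxy)‑3,5‑dimethoxyphenyl]propanoic acid
Conditions: HCO2H/Et3N (5:2), 100 °C; aq. HCl work‑up
Reagents that add atoms: Meldrum's acid, CC1(C)OC(=O)CC(=O)O1 (supplies CH2–CO2H; formate gives only H)
Why: Knoevenagel condensation, formate hydride conjugate reduction of the arylidene Meldrum's acid, then hydrolysis/decarboxylation in one pot; no Pd/H2, so the benzyl ether survives. No stereocentre.

**Step 2**
Reactants: 3, the propanoic acid; 4, (S)‑4‑benzyl‑2‑oxazolidinone
Product: 5, (S)‑4‑benzyl‑3‑{3‑[4‑(benzyloxy)‑3,5‑dimethoxyphenyl]propanoyl}oxazolidin‑2‑one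
Conditions: PivCl, Et3N, THF, −20 °C; then 4, LiCl, −20 °C → rt
Reagents that add atoms: (S)‑4‑benzyl‑2‑oxazolidinone, O=C1N[C@@H](Cc2ccccc2)CO1
Why: Mixed‑anhydride N‑acylation installs the Evans auxiliary; the pivaloyl group leaves no atoms.

**Step 3**
Reactants: 5, the imide; 6, tert‑butyl bromoacetate
Product: 7, tert‑butyl (3R)‑3‑[4‑(benzyloxy)‑3,5‑dimethoxybenzyl]‑4‑[(4S)‑4‑benzyl‑2‑oxooxazolidin‑3‑yl]‑4‑oxobutanoate
Conditions: NaHMDS, THF, −78 °C; then 6, −78 → −40 °C
Reagents that add atoms: tert‑butyl bromoacetate, CC(C)(C)OC(=O)CBr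
Why: Evans asymmetric alkylation; the chelated (Z)‑sodium enolate is attacked on the face opposite the auxiliary's C4‑benzyl group, giving the (R) centre (future C8') with expected dr ≥ 95:5, and the minor isomer is removable by chromatography.

**Step 4**
Reactants: 7, the alkylated imide
Product: 8, (R)‑4‑[4‑(benzyloxy)‑3,5‑dimethoxybenzyl]dihydrofuran‑2(3H)‑one (auxiliary 4 recovered)
Conditions: LiBH4, MeOH (1 equiv), THF, 0 °C; then TsOH·H2O (cat.), PhMe, 80 °C
Reagents that add atoms: none
Why: Chemoselective reductive cleavage of the imide (the tert‑butyl ester survives) gives the γ‑hydroxy ester, which lactonises under acid with loss of tert‑butanol; the stereocentre ends up β to the carbonyl and cannot epimerise.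

**Step 5**
Reactants: 8, the (R)‑lactone; 1, 4‑(benzyloxy)‑3,5‑dimethoxybenzaldehyde
Product: 9, (3S,4R)‑4‑[4‑(benzyloxy)‑3,5‑dimethoxybenzyl]‑3‑{[4‑(benzyloxy)‑3,5‑dimethoxyphenyl](hydroxy)methyl}dihydrofuran‑2(3H)‑one (3,4‑trans; mixture of carbinol epimers)
Conditions: LiHMDS, THF, −78 °C; then 1, −78 °C; AcOH quench at −78 °C
Reagents that add atoms: aldehyde 1, COc1cc(C=O)cc(OC)c1OCc1ccccc1
Why: Lactone enolate aldol; the aldehyde approaches anti to the β‑arylmethyl group, setting C8 trans to C8'. The C7 carbinol mixture does not matter because C7 is re‑set in step 7.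

**Step 6**
Reactants: 9, the aldol lactone
Product: 10, (2R,3R)‑2‑[4‑(benzyloxy)‑3,5‑dimethoxybenzyl]‑3‑{[4‑(benzyloxy)‑3,5‑dimethoxyphenyl](hydroxy)methyl}butane‑1,4‑diol (carbinol epimers)
Conditions: LiAlH4, THF, 0 °C → rt (lactone added to the hydride)
Reagents that add atoms: none
Why: Hydride reduction of the lactone to the 1,4‑diol; benzyl and methyl ethers are inert, and C8/C8' are no longer α to a carbonyl afterwards.

**Step 7**
Reactants: 10, the triol
Product: 11, [(2S,3R,4R)‑4‑[4‑(benzyloxy)‑3,5‑dimethoxybenzyl]‑2‑[4‑(benzyloxy)‑3,5‑dimethoxyphenyl]tetrahydrofuran‑3‑yl]methanol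
Conditions: CSA (0.1 equiv), CH2Cl2 (0.02 M), 0 °C → rt
Reagents that add atoms: none
Why: SN1 cycloetherification; the electron‑rich benzylic alcohol ionises and is trapped 5‑exo by the C9'–OH (the C9–OH could only give an oxetane). Both carbinol epimers converge, and reversible ionisation delivers the more stable 2,3‑trans aryl (7S). The trans lactone relationship translates into the required 8,8'‑cis (CH2OH/benzyl) THF.

**Step 8**
Reactants: 11, the bis‑benzyl ether
Product: 12, (+)‑(7S,8R,8'R)‑5,5'‑dimethoxylariciresinol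
Conditions: H2 (1 atm), 10% Pd/C, EtOAc, rt; stop when debenzylation is complete
Reagents that add atoms: none
Why: Catalytic hydrogenolysis of aryl benzyl ethers is much faster under neutral conditions than cleavage of the cyclic benzylic C7–O bond; no stereocentre is touched.

## Compound list

1 | 4‑(benzyloxy)‑3,5‑dimethoxybenzaldehyde | COc1cc(C=O)cc(OC)c1OCc1ccccc1 | starting material
2 | Meldrum's acid | CC1(C)OC(=O)CC(=O)O1 | starting material
3 | 3‑[4‑(benzyloxy)‑3,5‑dimethoxyphenyl]propanoic acid | COc1cc(CCC(=O)O)cc(OC)c1OCc1ccccc1 | intermediate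
4 | (S)‑4‑benzyl‑2‑oxazolidinone | O=C1N[C@@H](Cc2ccccc2)CO1 | starting material
5 | (S)‑4‑benzyl‑3‑{3‑[4‑(benzyloxy)‑3,5‑dimethoxyphenyl]propanoyl}oxazolidin‑2‑one | COc1cc(CCC(=O)N2C(=O)OC[C@@H]2Cc2ccccc2)cc(OC)c1OCc1ccccc1 | intermediate
6 | tert‑butyl bromoacetate | CC(C)(C)OC(=O)CBr | starting material
7 | tert‑butyl (3R)‑3‑[4‑(benzyloxy)‑3,5‑dimethoxybenzyl]‑4‑[(4S)‑4‑benzyl‑2‑oxooxazolidin‑3‑yl]‑4‑oxobutanoate | COc1cc(C[C@H](CC(=O)OC(C)(C)C)C(=O)N2C(=O)OC[C@@H]2Cc2ccccc2)cc(OC)c1OCc1ccccc1 | intermediate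
8 | (R)‑4‑[4‑(benzyloxy)‑3,5‑dimethoxybenzyl]dihydrofuran‑2(3H)‑one | COc1cc(C[C@H]2COC(=O)C2)cc(OC)c1OCc1ccccc1 | intermediate
9 | (3S,4R)‑4‑[4‑(benzyloxy)‑3,5‑dimethoxybenzyl]‑3‑{[4‑(benzyloxy)‑3,5‑dimethoxyphenyl](hydroxy)methyl}dihydrofuran‑2(3H)‑one (carbinol epimers) | COc1cc(C[C@H]2COC(=O)[C@@H]2C(O)c2cc(OC)c(OCc3ccccc3)c(OC)c2)cc(OC)c1OCc1ccccc1 | intermediate
10 | (2R,3R)‑2‑[4‑(benzyloxy)‑3,5‑dimethoxybenzyl]‑3‑{[4‑(benzyloxy)‑3,5‑dimethoxyphenyl](hydroxy)methyl}butane‑1,4‑diol (carbinol epimers) | COc1cc(C[C@@H](CO)[C@H](CO)C(O)c2cc(OC)c(OCc3ccccc3)c(OC)c2)cc(OC)c1OCc1ccccc1 | intermediate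
11 | [(2S,3R,4R)‑4‑[4‑(benzyloxy)‑3,5‑dimethoxybenzyl]‑2‑[4‑(benzyloxy)‑3,5‑dimethoxyphenyl]tetrahydrofuran‑3‑yl]methanol | COc1cc(C[C@H]2CO[C@H](c3cc(OC)c(OCc4ccccc4)c(OC)c3)[C@H]2CO)cc(OC)c1OCc1ccccc1 | intermediate
12 | (+)‑(7S,8R,8'R)‑5,5'‑dimethoxylariciresinol | COc1cc(C[C@H]2CO[C@H](c3cc(OC)c(O)c(OC)c3)[C@H]2CO)cc(OC)c1O | target

## Summary

**Total steps:** 8. **Longest linear sequence:** 8 (from 1; aldehyde 1 is used twice).

**Steps most likely to fail, with fallbacks**

1. **Step 7, acid cycloetherification.** Risks are competing Friedel–Crafts closure onto the other ring (aryltetralin, lyoniresinol‑type) and incomplete C7 selectivity. Fallback: an oxidative ring closure instead of an ionising one. Alkylate lactone 8 with 4‑(benzyloxy)‑3,5‑dimethoxybenzyl bromide (trans), reduce with LiAlH4 and debenzylate to (8R,8'R)‑5,5'‑dimethoxysecoisolariciresinol. Then treat with about 1 equiv DDQ, so the p‑quinone methide formed at C7 is trapped 5‑exo by the C9'–OH. The cost is that this C2‑symmetric diol can over‑oxidise to syringaresinol, so mono‑cyclisation is statistically limited.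

2. **Step 8, hydrogenolysis.** Risk is over‑reduction of the benzylic C7–O bond to the secoisolariciresinol analogue. Fallback: change the order and the reactive intermediate. Debenzylate triol 10 first (H2, Pd/C), then close the ring on the free bis‑phenol through its p‑quinone methide under trace acid, so no reducing step follows THF formation. Alternatively carry the phenols as allyl ethers from the start and remove them with Pd(0)/morpholine.

3. **Step 5, lactone aldol.** Risks are retro‑aldol on warming and an electron‑rich, sluggish aldehyde. Fallback: make the C7–C8 bond by irreversible Claisen acylation of the enolate of 8 with 4‑(benzyloxy)‑3,5‑dimethoxybenzoyl chloride. The resulting trans β‑keto lactone is reduced by LiAlH4 at both the ketone and the lactone to the same triol 10, since C7 configuration is irrelevant before step 7.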